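**Retrosynthetic overview**

1. The strategy rests on ring A (C1 CO2H, C2 OMe, C3 CH(OAc)CH2CHMe2, C6 OAr): the carboxyl carbon C1 lies between the methoxy carbon C2 and the ether carbon C6, the pattern left when an oxygen nucleophile and CO2 add across C6≡C1 of a 3-methoxyaryne.
2. Key disconnection: the C6–OAr and C1–CO2H bonds together, giving silyl triflate 12 (aryne 19), the phenoxide of bromophenol 17 and CO2; then the C6'–CH=CH bond of ring B (Heck reaction on the bromide); the acetate and the free C2'–OH come last.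
3. Triflate 12 comes from 4-bromo-3-methoxyphenol: carbamate, Negishi acylation, CBS reduction to the (S)-carbinol, silyl ether, directed ortho-silylation, carbamate cleavage, triflation.
4. Bromophenol 17 comes from 2-hydroxy-4-methylbenzaldehyde: PMB ether, Baeyer–Villiger oxidation, ortho-bromination.
5. No ring is formed; both benzene rings are bought and are joined in step 11.

Key step: step 11

Remark: the benzylic centre of the target reads as (S). The carbamate is chosen as the N,N-diethyl compound so that no N–H is present in the organolithium steps. Ring B is numbered C1' (ether O), C2' (OH), C4' (CH3), C6' (enone).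

**Route**

Step 1
Reactants: 1 4-bromo-3-methoxyphenol
Product: 2 4-bromo-3-methoxyphenyl N,N-diethylcarbamate
Conditions: Et2NCOCl, K2CO3, MeCN, reflux
Reagents that add atoms: N,N-diethylcarbamoyl chloride, CCN(CC)C(Cl)=O
Why: O-carbamoylation of the phenoxide (acyl substitution) gives a tertiary carbamate that survives the bromine–lithium exchange and later directs the ortho-metalation.

Step 2
Reactants: 2 4-bromo-3-methoxyphenyl N,N-diethylcarbamate; 3 isovaleryl chloride
Product: 6 3-methoxy-4-(3-methylbutanoyl)phenyl N,N-diethylcarbamate, via aryllithium 4 (not isolated), via arylzinc chloride 5 (not isolated)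
Conditions: n-BuLi, THF, −78 °C; ZnCl2, −78 → 0 °C; Pd(PPh3)4 (cat.), 3, 0 °C → rt
Reagents that add atoms: none
Why: Bromine–lithium exchange at −78 °C is faster than attack on the diethylcarbamate, and after transmetalation to zinc the Negishi acylation under zerovalent palladium catalysis stops at the ketone.

Step 3
Reactants: 6 3-methoxy-4-(3-methylbutanoyl)phenyl N,N-diethylcarbamate
Product: 7 4-[(1S)-1-hydroxy-3-methylbutyl]-3-methoxyphenyl N,N-diethylcarbamate
Conditions: (R)-2-methyl-CBS-oxazaborolidine (cat.), BH3·SMe2, THF, −20 °C; MeOH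
Reagents that add atoms: none
Why: Corey–Bakshi–Shibata reduction, in which the ketone binds the catalyst boron with the aryl group as the large substituent and the N-bound borane delivers hydride to the Re face, which should set the (S)-carbinol.

Step 4
Reactants: 7 4-[(1S)-1-hydroxy-3-methylbutyl]-3-methoxyphenyl N,N-diethylcarbamate
Product: 8 4-[(1S)-1-(tert-butyldimethylsilyloxy)-3-methylbutyl]-3-methoxyphenyl N,N-diethylcarbamate
Conditions: TBSOTf, 2,6-lutidine, CH2Cl2, 0 °C
Reagents that add atoms: tert-butyldimethylsilyl triflate, CC(C)(C)[Si](C)(C)OS(=O)(=O)C(F)(F)F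
Why: O-silylation with the silyl triflate protects the hindered benzylic alcohol without touching the C–O bond, so the configuration is kept.

Step 5
Reactants: 8 4-[(1S)-1-(tert-butyldimethylsilyloxy)-3-methylbutyl]-3-methoxyphenyl N,N-diethylcarbamate
Product: 10 4-[(1S)-1-(tert-butyldimethylsilyloxy)-3-methylbutyl]-3-methoxy-2-(trimethylsilyl)phenyl N,N-diethylcarbamate, via 2-lithio carbamate 9 (not isolated)
Conditions: s-BuLi, TMEDA, THF, −78 °C; TMSCl, −78 °C → rt
Reagents that add atoms: chlorotrimethylsilane, C[Si](C)(C)Cl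
Why: Directed ortho-metalation, in which the C2–H between the carbamate and the methoxy group is the most acidic and best coordinated site, and the TMSCl quench at −78 °C precedes the anionic ortho-Fries rearrangement.

Step 6
Reactants: 10 4-[(1S)-1-(tert-butyldimethylsilyloxy)-3-methylbutyl]-3-methoxy-2-(trimethylsilyl)phenyl N,N-diethylcarbamate
Product: 11 4-[(1S)-1-(tert-butyldimethylsilyloxy)-3-methylbutyl]-3-methoxy-2-(trimethylsilyl)phenol
Conditions: Cp2Zr(H)Cl, THF, rt; aq. NaHCO3
Reagents that add atoms: none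
Why: Reductive cleavage of the aryl O-carbamate with the Schwartz reagent (hydrozirconation of the carbonyl, collapse to the zirconium phenoxide) is mild enough to leave the silyl ether and the aryl silane intact.

Step 7
Reactants: 11 4-[(1S)-1-(tert-butyldimethylsilyloxy)-3-methylbutyl]-3-methoxy-2-(trimethylsilyl)phenol
Product: 12 3-methoxy-4-[(1S)-1-(tert-butyldimethylsilyloxy)-3-methylbutyl]-2-(trimethylsilyl)phenyl trifluoromethanesulfonate
Conditions: Tf2O, pyridine, CH2Cl2, −20 → 0 °C
Reagents that add atoms: trifluoromethanesulfonic anhydride, O=S(=O)(OS(=O)(=O)C(F)(F)F)C(F)(F)F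
Why: O-sulfonylation of the phenol, with pyridine taking up the triflic acid so that ipso-protodesilylation and loss of the silyl ether are avoided.

Step 8
Reactants: 13 2-hydroxy-4-methylbenzaldehyde
Product: 14 2-(4-methoxybenzyloxy)-4-methylbenzaldehyde
Conditions: PMBCl, K2CO3, n-Bu4NI (cat.), DMF, 50 °C
Reagents that add atoms: 4-methoxybenzyl chloride, COc1ccc(CCl)cc1
Why: Williamson etherification of the salicylaldehyde phenoxide fixes the PMB group on the oxygen that becomes C2'–OH of the target.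

Step 9
Reactants: 14 2-(4-methoxybenzyloxy)-4-methylbenzaldehyde
Product: 16 2-(4-methoxybenzyloxy)-4-methylphenol, via aryl formate 15 (not isolated)
Conditions: mCPBA, CH2Cl2, 0 °C → rt; K2CO3, MeOH, rt
Reagents that add atoms: 3-chloroperbenzoic acid, O=C(OO)c1cccc(Cl)c1
Why: Baeyer–Villiger (Dakin-type) oxidation, in which the electron-rich ortho-alkoxy aryl group migrates in the Criegee intermediate and the formate is then methanolysed to the phenol.

Step 10
Reactants: 16 2-(4-methoxybenzyloxy)-4-methylphenol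
Product: 17 2-bromo-6-(4-methoxybenzyloxy)-4-methylphenol
Conditions: NBS, i-Pr2NH (cat.), CH2Cl2, −20 → 0 °C
Reagents that add atoms: N-bromosuccinimide, O=C1CCC(=O)N1Br
Why: Amine-mediated electrophilic bromination delivers bromine through the hydrogen-bonded N-bromoamine to the position ortho to the free hydroxyl, the para position being blocked by the methyl group.

Step 11
Reactants: 12 3-methoxy-4-[(1S)-1-(tert-butyldimethylsilyloxy)-3-methylbutyl]-2-(trimethylsilyl)phenyl trifluoromethanesulfonate; 17 2-bromo-6-(4-methoxybenzyloxy)-4-methylphenol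
Product: 20 6-[2-bromo-6-(4-methoxybenzyloxy)-4-methylphenoxy]-3-[(1S)-1-(tert-butyldimethylsilyloxy)-3-methylbutyl]-2-methoxybenzoic acid, via potassium phenoxide 18 (not isolated), via 3-methoxyaryne 19 (not isolated)
Conditions: 17, KH, THF, 0 °C; CO2 (1 atm), 18-crown-6, CsF, slow addition of 12, THF, 0 °C → rt; aq. HCl to pH 3, 0 °C
Reagents that add atoms: carbon dioxide, O=C=O
Why: Proposed new method: fluoride attacks the trimethylsilyl group of 12, triflate leaves and aryne 19 forms; the oxygen of phenoxide 18 adds to the aryne carbon remote from the methoxy group (C6), and the aryl anion left at C1, stabilised inductively by the oxygens at C2 and C6, adds to CO2 to give the carboxylate. The closest known reactions are the fluoride-induced three-component coupling of arynes, amines and CO2 to anthranilic acids and the aryne O-arylation of phenols; a phenoxide as the nucleophile in the CO2 coupling is the untested part. No ring is closed and no stereocenter is formed, and the silyloxy-bearing centre at the C3 side chain is not touched. The step needs regioselective addition and capture of the anion by CO2 and not by a proton: the first is secured by the C2 methoxy group, which distorts the aryne so that attack meta to it is favoured and leaves the crowded position beside it for the small electrophile; the second by a preformed, proton-free phenoxide (KH gives only hydrogen) in THF, not acetonitrile, under CO2. Both ether carbons carry two ortho substituents, a case that is slow in Ullmann or SNAr coupling but not in aryne capture, and O-carboxylation of the hindered, bromine-bearing phenoxide is reversible, so free phenoxide remains available.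

Step 12
Reactants: 20 6-[2-bromo-6-(4-methoxybenzyloxy)-4-methylphenoxy]-3-[(1S)-1-(tert-butyldimethylsilyloxy)-3-methylbutyl]-2-methoxybenzoic acid; 21 methyl vinyl ketone
Product: 22 3-[(1S)-1-(tert-butyldimethylsilyloxy)-3-methylbutyl]-2-methoxy-6-{2-(4-methoxybenzyloxy)-4-methyl-6-[(1E)-3-oxobut-1-en-1-yl]phenoxy}benzoic acid
Conditions: Pd2(dba)3 (cat.), [(t-Bu)3PH]BF4 (cat.), Cy2NMe, 21 (excess), 1,4-dioxane, 60 °C
Reagents that add atoms: none
Why: Mizoroki–Heck reaction, in which oxidative addition of zerovalent palladium into the C6'–Br bond, syn insertion of the enone and syn β-hydride elimination should give the (E)-enone, the acid being carried as its ammonium carboxylate.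

Step 13
Reactants: 22 3-[(1S)-1-(tert-butyldimethylsilyloxy)-3-methylbutyl]-2-methoxy-6-{2-(4-methoxybenzyloxy)-4-methyl-6-[(1E)-3-oxobut-1-en-1-yl]phenoxy}benzoic acid
Product: 23 3-[(1S)-1-hydroxy-3-methylbutyl]-2-methoxy-6-{2-(4-methoxybenzyloxy)-4-methyl-6-[(1E)-3-oxobut-1-en-1-yl]phenoxy}benzoic acid
Conditions: TBAF, AcOH, THF, rt → 40 °C
Reagents that add atoms: none
Why: Fluoride desilylation driven by the Si–F bond, buffered with acetic acid to spare the enone, breaks only the O–Si bond, so the (S) centre is kept.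

Step 14
Reactants: 23 3-[(1S)-1-hydroxy-3-methylbutyl]-2-methoxy-6-{2-(4-methoxybenzyloxy)-4-methyl-6-[(1E)-3-oxobut-1-en-1-yl]phenoxy}benzoic acid
Product: 25 3-[(1S)-1-acetoxy-3-methylbutyl]-2-methoxy-6-{2-(4-methoxybenzyloxy)-4-methyl-6-[(1E)-3-oxobut-1-en-1-yl]phenoxy}benzoic acid, via mixed acetic anhydride 24 (not isolated)
Conditions: Ac2O, pyridine, DMAP (cat.), CH2Cl2, 0 °C → rt; aq. NaHCO3, THF, rt; acidify to pH 3
Reagents that add atoms: acetic anhydride, CC(=O)OC(C)=O
Why: DMAP-catalysed O-acetylation of the secondary alcohol, in which the acid passes through a mixed anhydride that is hydrolysed at its acetyl carbonyl on work-up, while the PMB ether prevents acetylation of the C2' phenol and its lactonisation onto the activated acid.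

Step 15
Reactants: 25 3-[(1S)-1-acetoxy-3-methylbutyl]-2-methoxy-6-{2-(4-methoxybenzyloxy)-4-methyl-6-[(1E)-3-oxobut-1-en-1-yl]phenoxy}benzoic acid
Product: 26 3-[(1S)-1-acetoxy-3-methylbutyl]-6-{2-hydroxy-4-methyl-6-[(1E)-3-oxobut-1-en-1-yl]phenoxy}-2-methoxybenzoic acid (CNP0281268.1)
Conditions: DDQ, CH2Cl2/pH 7 phosphate buffer, 0 °C → rt
Reagents that add atoms: none
Why: Oxidative PMB cleavage (hydride abstraction from the anisyl methylene by DDQ, then hydrolysis of the hemiacetal) runs under neutral conditions that should spare the ionisable benzylic acetate, the enone and the acid.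

**Compound list**

1 | 4-bromo-3-methoxyphenol | COc1cc(O)ccc1Br | starting material
2 | 4-bromo-3-methoxyphenyl N,N-diethylcarbamate | CCN(CC)C(=O)Oc1ccc(Br)c(OC)c1 | intermediate
3 | isovaleryl chloride (3-methylbutanoyl chloride) | CC(C)CC(Cl)=O | starting material
4 | [4-(diethylcarbamoyloxy)-2-methoxyphenyl]lithium | CCN(CC)C(=O)Oc1ccc([Li])c(OC)c1 | intermediate
5 | [4-(diethylcarbamoyloxy)-2-methoxyphenyl]zinc chloride | CCN(CC)C(=O)Oc1ccc([Zn]Cl)c(OC)c1 | intermediate
6 | 3-methoxy-4-(3-methylbutanoyl)phenyl N,N-diethylcarbamate | CCN(CC)C(=O)Oc1ccc(C(=O)CC(C)C)c(OC)c1 | intermediate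
7 | 4-[(1S)-1-hydroxy-3-methylbutyl]-3-methoxyphenyl N,N-diethylcarbamate | CCN(CC)C(=O)Oc1ccc([C@H](CC(C)C)O)c(OC)c1 | intermediate
8 | 4-[(1S)-1-(tert-butyldimethylsilyloxy)-3-methylbutyl]-3-methoxyphenyl N,N-diethylcarbamate | CCN(CC)C(=O)Oc1ccc([C@H](CC(C)C)O[Si](C)(C)C(C)(C)C)c(OC)c1 | intermediate
9 | {6-(diethylcarbamoyloxy)-3-[(1S)-1-(tert-butyldimethylsilyloxy)-3-methylbutyl]-2-methoxyphenyl}lithium | CCN(CC)C(=O)Oc1ccc([C@H](CC(C)C)O[Si](C)(C)C(C)(C)C)c(OC)c1[Li] | intermediate
10 | 4-[(1S)-1-(tert-butyldimethylsilyloxy)-3-methylbutyl]-3-methoxy-2-(trimethylsilyl)phenyl N,N-diethylcarbamate | CCN(CC)C(=O)Oc1ccc([C@H](CC(C)C)O[Si](C)(C)C(C)(C)C)c(OC)c1[Si](C)(C)C | intermediate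
11 | 4-[(1S)-1-(tert-butyldimethylsilyloxy)-3-methylbutyl]-3-methoxy-2-(trimethylsilyl)phenol | Oc1ccc([C@H](CC(C)C)O[Si](C)(C)C(C)(C)C)c(OC)c1[Si](C)(C)C | intermediate
12 | 3-methoxy-4-[(1S)-1-(tert-butyldimethylsilyloxy)-3-methylbutyl]-2-(trimethylsilyl)phenyl trifluoromethanesulfonate | COc1c([C@H](CC(C)C)O[Si](C)(C)C(C)(C)C)ccc(OS(=O)(=O)C(F)(F)F)c1[Si](C)(C)C | intermediate
13 | 2-hydroxy-4-methylbenzaldehyde | Cc1ccc(C=O)c(O)c1 | starting material
14 | 2-(4-methoxybenzyloxy)-4-methylbenzaldehyde | Cc1ccc(C=O)c(OCc2ccc(OC)cc2)c1 | intermediate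
15 | 2-(4-methoxybenzyloxy)-4-methylphenyl formate | Cc1ccc(OC=O)c(OCc2ccc(OC)cc2)c1 | intermediate
16 | 2-(4-methoxybenzyloxy)-4-methylphenol | Cc1ccc(O)c(OCc2ccc(OC)cc2)c1 | intermediate
17 | 2-bromo-6-(4-methoxybenzyloxy)-4-methylphenol | Cc1cc(Br)c(O)c(OCc2ccc(OC)cc2)c1 | intermediate
18 | potassium 2-bromo-6-(4-methoxybenzyloxy)-4-methylphenoxide | Cc1cc(Br)c([O-])c(OCc2ccc(OC)cc2)c1.[K+] | intermediate
19 | 3-methoxy-4-[(1S)-1-(tert-butyldimethylsilyloxy)-3-methylbutyl]benzyne (1,2-didehydrobenzene) | COC1=C([C@H](CC(C)C)O[Si](C)(C)C(C)(C)C)C=CC#C1 | intermediate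
20 | 6-[2-bromo-6-(4-methoxybenzyloxy)-4-methylphenoxy]-3-[(1S)-1-(tert-butyldimethylsilyloxy)-3-methylbutyl]-2-methoxybenzoic acid | COc1c([C@H](CC(C)C)O[Si](C)(C)C(C)(C)C)ccc(Oc2c(OCc3ccc(OC)cc3)cc(C)cc2Br)c1C(=O)O | intermediate
21 | methyl vinyl ketone (but-3-en-2-one) | C=CC(C)=O | starting material
22 | 3-[(1S)-1-(tert-butyldimethylsilyloxy)-3-methylbutyl]-2-methoxy-6-{2-(4-methoxybenzyloxy)-4-methyl-6-[(1E)-3-oxobut-1-en-1-yl]phenoxy}benzoic acid | COc1c([C@H](CC(C)C)O[Si](C)(C)C(C)(C)C)ccc(Oc2c(OCc3ccc(OC)cc3)cc(C)cc2/C=C/C(C)=O)c1C(=O)O | intermediate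
23 | 3-[(1S)-1-hydroxy-3-methylbutyl]-2-methoxy-6-{2-(4-methoxybenzyloxy)-4-methyl-6-[(1E)-3-oxobut-1-en-1-yl]phenoxy}benzoic acid | COc1c([C@H](CC(C)C)O)ccc(Oc2c(OCc3ccc(OC)cc3)cc(C)cc2/C=C/C(C)=O)c1C(=O)O | intermediate
24 | acetic 3-[(1S)-1-acetoxy-3-methylbutyl]-2-methoxy-6-{2-(4-methoxybenzyloxy)-4-methyl-6-[(1E)-3-oxobut-1-en-1-yl]phenoxy}benzoic anhydride | COc1c([C@H](CC(C)C)OC(C)=O)ccc(Oc2c(OCc3ccc(OC)cc3)cc(C)cc2/C=C/C(C)=O)c1C(=O)OC(C)=O | intermediate
25 | 3-[(1S)-1-acetoxy-3-methylbutyl]-2-methoxy-6-{2-(4-methoxybenzyloxy)-4-methyl-6-[(1E)-3-oxobut-1-en-1-yl]phenoxy}benzoic acid | COc1c([C@H](CC(C)C)OC(C)=O)ccc(Oc2c(OCc3ccc(OC)cc3)cc(C)cc2/C=C/C(C)=O)c1C(=O)O | intermediate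
26 | 3-[(1S)-1-acetoxy-3-methylbutyl]-6-{2-hydroxy-4-methyl-6-[(1E)-3-oxobut-1-en-1-yl]phenoxy}-2-methoxybenzoic acid (CNP0281268.1) | COc1c([C@H](CC(C)C)OC(C)=O)ccc(Oc2c(O)cc(C)cc2/C=C/C(C)=O)c1C(=O)O | target

**Step count and risks**

Total step count: 15 (steps 1–7 for triflate 12, steps 8–10 for bromophenol 17, steps 11–15 from the coupling to the target).
Longest linear sequence: 12 steps (steps 1–7, 11, 12–15, from 4-bromo-3-methoxyphenol).

Steps most likely to fail:

1. Step 11 (three-component aryne coupling). The C1 aryl anion may be protonated before it meets CO2, which gives the plain diaryl ether. The phenoxide may be tied up as its O-carbonate, which slows the arylation or transfers the carboxyl group to the wrong atom. The carboxylate formed may itself be arylated by the aryne. The fallback uses known chemistry only and builds the same two bonds by SNAr and aldehyde oxidation; it sets out from isovaleryl chloride 3 and bromophenol 17 and comes back at acid 20.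
   - Purchased 1-bromo-4-fluoro-2-methoxybenzene F1 is taken through the conditions of step 2 (n-BuLi; ZnCl2; Pd(PPh3)4, 3), by way of (4-fluoro-2-methoxyphenyl)lithium F2 and (4-fluoro-2-methoxyphenyl)zinc chloride F3, to 1-(4-fluoro-2-methoxyphenyl)-3-methylbutan-1-one F4.
   - Reduction as in step 3 gives (1S)-1-(4-fluoro-2-methoxyphenyl)-3-methylbutan-1-ol F5, and silylation as in step 4 gives its tert-butyldimethylsilyl ether F6.
   - Lithiation between fluorine and methoxy (n-BuLi, TMEDA, THF, −78 °C) gives the 3-lithio compound F7, and DMF converts it into 6-fluoro-2-methoxy-3-[(1S)-1-(tert-butyldimethylsilyloxy)-3-methylbutyl]benzaldehyde F8.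
   - SNAr displacement of the aldehyde-activated fluoride by 17 (K2CO3, DMA, 110 °C) gives 6-[2-bromo-6-(4-methoxybenzyloxy)-4-methylphenoxy]-2-methoxy-3-[(1S)-1-(tert-butyldimethylsilyloxy)-3-methylbutyl]benzaldehyde F9.
   - Pinnick oxidation (NaClO2, NaH2PO4, 2-methyl-2-butene, t-BuOH/H2O) returns 20.

2. Step 5 (directed ortho-silylation). Metalation may go to C6 or to the benzylic C–H, the side chain next to the methoxy group may slow silylation of the crowded C2 anion, and the carbamoyl group may migrate (anionic ortho-Fries) on warming. The fallback installs silicon before the side chain; it sets out from carbamate 2 and comes back at 10.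
   - LDA with TMSCl present from the start (in situ quench, THF, −78 °C) passes through the 2-lithio carbamate F10 and gives 4-bromo-3-methoxy-2-(trimethylsilyl)phenyl N,N-diethylcarbamate F11.
   - The conditions of step 2 then lead through the aryllithium F12 and the arylzinc chloride F13 to 3-methoxy-4-(3-methylbutanoyl)-2-(trimethylsilyl)phenyl N,N-diethylcarbamate F14.
   - Reduction as in step 3 gives 4-[(1S)-1-hydroxy-3-methylbutyl]-3-methoxy-2-(trimethylsilyl)phenyl N,N-diethylcarbamate F15, and silylation as in step 4 gives 10.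

3. Step 12 (Heck reaction). Methyl vinyl ketone may polymerise, the neighbouring carboxylate may bind the catalyst, the arylpalladium intermediate may attack C5–H of ring A (closure to a dibenzofuran), or the bromide may be reduced. The fallback separates C–C coupling from enone formation; it sets out from 20 and comes back at 22.
   - Suzuki–Miyaura coupling with potassium vinyltrifluoroborate (PdCl2(dppf), Cs2CO3, THF/H2O, 70 °C) gives 6-[2-ethenyl-6-(4-methoxybenzyloxy)-4-methylphenoxy]-3-[(1S)-1-(tert-butyldimethylsilyloxy)-3-methylbutyl]-2-methoxybenzoic acid F16.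
   - Olefin cross-metathesis of F16 with methyl vinyl ketone 21 (second-generation Hoveyda–Grubbs catalyst, CH2Cl2, 40 °C) should give the (E)-enone 22.

**Further compounds**

F1 | step 11 | 1-bromo-4-fluoro-2-methoxybenzene (purchased) | COc1cc(F)ccc1Br
F2 | step 11 | (4-fluoro-2-methoxyphenyl)lithium | COc1cc(F)ccc1[Li]
F3 | step 11 | (4-fluoro-2-methoxyphenyl)zinc chloride | COc1cc(F)ccc1[Zn]Cl
F4 | step 11 | 1-(4-fluoro-2-methoxyphenyl)-3-methylbutan-1-one | COc1cc(F)ccc1C(=O)CC(C)C
F5 | step 11 | (1S)-1-(4-fluoro-2-methoxyphenyl)-3-methylbutan-1-ol | COc1cc(F)ccc1[C@H](CC(C)C)O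
F6 | step 11 | tert-butyl{[(1S)-1-(4-fluoro-2-methoxyphenyl)-3-methylbutyl]oxy}dimethylsilane | COc1cc(F)ccc1[C@H](CC(C)C)O[Si](C)(C)C(C)(C)C
F7 | step 11 | {6-fluoro-2-methoxy-3-[(1S)-1-(tert-butyldimethylsilyloxy)-3-methylbutyl]phenyl}lithium | COc1c([C@H](CC(C)C)O[Si](C)(C)C(C)(C)C)ccc(F)c1[Li]
F8 | step 11 | 6-fluoro-2-methoxy-3-[(1S)-1-(tert-butyldimethylsilyloxy)-3-methylbutyl]benzaldehyde | COc1c([C@H](CC(C)C)O[Si](C)(C)C(C)(C)C)ccc(F)c1C=O
F9 | step 11 | 6-[2-bromo-6-(4-methoxybenzyloxy)-4-methylphenoxy]-2-methoxy-3-[(1S)-1-(tert-butyldimethylsilyloxy)-3-methylbutyl]benzaldehyde | COc1c([C@H](CC(C)C)O[Si](C)(C)C(C)(C)C)ccc(Oc2c(OCc3ccc(OC)cc3)cc(C)cc2Br)c1C=O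
F10 | step 5 | [3-bromo-6-(diethylcarbamoyloxy)-2-methoxyphenyl]lithium | CCN(CC)C(=O)Oc1ccc(Br)c(OC)c1[Li]
F11 | step 5 | 4-bromo-3-methoxy-2-(trimethylsilyl)phenyl N,N-diethylcarbamate | CCN(CC)C(=O)Oc1ccc(Br)c(OC)c1[Si](C)(C)C
F12 | step 5 | [4-(diethylcarbamoyloxy)-2-methoxy-3-(trimethylsilyl)phenyl]lithium | CCN(CC)C(=O)Oc1ccc([Li])c(OC)c1[Si](C)(C)C
F13 | step 5 | [4-(diethylcarbamoyloxy)-2-methoxy-3-(trimethylsilyl)phenyl]zinc chloride | CCN(CC)C(=O)Oc1ccc([Zn]Cl)c(OC)c1[Si](C)(C)C
F14 | step 5 | 3-methoxy-4-(3-methylbutanoyl)-2-(trimethylsilyl)phenyl N,N-diethylcarbamate | CCN(CC)C(=O)Oc1ccc(C(=O)CC(C)C)c(OC)c1[Si](C)(C)C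
F15 | step 5 | 4-[(1S)-1-hydroxy-3-methylbutyl]-3-methoxy-2-(trimethylsilyl)phenyl N,N-diethylcarbamate | CCN(CC)C(=O)Oc1ccc([C@H](CC(C)C)O)c(OC)c1[Si](C)(C)C
F16 | step 12 | 6-[2-ethenyl-6-(4-methoxybenzyloxy)-4-methylphenoxy]-3-[(1S)-1-(tert-butyldimethylsilyloxy)-3-methylbutyl]-2-methoxybenzoic acid | COc1c([C@H](CC(C)C)O[Si](C)(C)C(C)(C)C)ccc(Oc2c(OCc3ccc(OC)cc3)cc(C)cc2C=C)c1C(=O)O
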